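## Structural features

The target is a daucane-type hydroazulene: cyclopentane ring A (C1, C2, C3, C3a, C8a) is trans-fused through the C3a–C8a bond to cycloheptanone ring B (C3a, C4–C8, C8a). Ring A carries a tertiary carbinol at C1 (hydroxyl β, isopropyl α) next to the ring-fusion methine C8a (H α). C8a lies between the all-carbon quaternary C3a (methyl β) and the oxygen-bearing C8, so C1, C8a, C8 and C3a form one block of contiguous stereocentres. Ring B is oxygenated on four consecutive carbons: a secondary alcohol at C5 and a tertiary alcohol at C6 (both α, a second adjacent pair of stereocentres), a ketone at C7, and a 4-hydroxybenzoate on the α-oxygen of C8. Fragile groups are the α-acyloxy ketone (C8 can epimerise, the ester is base-labile and can migrate), the tertiary C1 alcohol (acid-promoted dehydration) and the free phenol. The real difficulty is twofold: the quaternary C3a at a trans 5–7 fusion has no heteroatom to help set it, and the C5–C8 oxidation pattern must be placed correctly relative to that remote centre. The key step exploits the fact that ring B divides into the five-carbon chain C7–C8–C8a–C3a–C4 and the two-carbon unit C5–C6. With C4 bonded back to C8a, the chain is a vinylcyclopropane fused to ring A, and C5–C6 is an alkyne carrying the C6 methyl, so C3a can be fixed before ring B exists.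

## Logic of the disconnections

23 to 22: the benzyl–oxygen bond of the phenol ether is cut. The phenol has to be masked while the aroyl group is attached and the enone is dihydroxylated, and hydrogenolysis is neutral enough for the α-acyloxy ketone. The demand is that no C=C bond is left at that point.

22 to 21: the C5–O and C6–O bonds are cut together. Both oxygens are α and cis, so they map onto one syn-dihydroxylation of a C5=C6 enone alkene, which removes two stereocentres at once. The forward step must attack the α face; the axial C3a methyl blocks the β face.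

21 to 19 and 20: the acyl C–O bond at O8 is cut. Esterification is placed before the dihydroxylation so that C8–OH is the only secondary hydroxyl present. The tertiary C1 hydroxyl must stay unreactive.

19 to 17: the C8–O bond is cut. C8 is the only α-position of the C7 ketone that can be deprotonated kinetically, so oxygen enters by electrophilic hydroxylation of the cross-conjugated enolate 18. The demand is attack on the α face, away from the angular methyl and the C1 branch.

17 to 15 through 16: the C7 carbonyl is taken back to a methylene. C7 is the ring CH2 on the methyl-bearing carbon of the C5=C6 alkene, the site an ene-type selenium oxidation prefers. This reduces ring B to one trisubstituted alkene. The demand is selectivity for C7 over the C6 methyl and over C4.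

15 to 14: the C1–isopropyl bond is cut. In 14 the C8a–C8 bond and the angular methyl both lie on the β face of the C1 carbonyl, so a nucleophile enters from α and the hydroxyl ends β. The addition must outrun enolisation towards C8a.

14 to 11 through 13 and 12: the C1 carbonyl goes back to the α-carbinol, silicon returns to C5, and the C8a–H and one C8–H bonds are removed to give the C8=C8a alkene. The C1 α-hydroxyl is then used a second time, to deliver hydrogen to the α face and fix C8a trans to the C3a methyl. Silicon shields the C5=C6 alkene during this hydrogenation. The demand is discrimination between the two alkenes of 11.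

11 to 7 and 10 (key): the C4–C5 and C6–C7 bonds are cut, which opens ring B into a ring-A vinylcyclopropane and an alkyne. One step then builds the seven-membered ring with both alkenes in place and leaves C3a untouched. Two selectivities are demanded: cleavage of the cyclopropane bond to C4, not to C3a, and methyl on C6. With a plain methyl-substituted terminal alkyne, the insertion step would place the larger substituent on the metal-bound carbon, which becomes C5. The alkyne therefore carries a silyl group larger than methyl, which takes that position and is removed later.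

10 to 8: the C–Si bond is cut; acetylide silylation, one step.

7 to 6: the two bonds from the cyclopropane methylene C4 to C3a and C8a are cut. Hydroxyl-directed methylene transfer to the ring alkene sets C3a and C8a relative to the C1 carbinol, so one early stereocentre fixes the quaternary centre. The terminal vinyl group must be left alone.

6 to 4 and 5, then 4 to 3 to 1: the sp2–sp2 bond C8a–C8 is cut (cross-coupling), then the carbinol C–H (enantioselective ketone reduction) and the C–Br bond (α-bromination of the enone). The only demand is high enantioselectivity in the reduction, since every later stereocentre is relayed from it.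

## Other disconnections considered

Alternative 1: The cut runs through ring A at C3–C3a and C1–C8a. In the forward direction a Lewis-acid-promoted Danheiser annulation joins cycloheptadienone A1 and allenylsilane A2. The allene terminus adds to C3a, silicon shifts, and the vinyl cation closes onto C8a to give hydroazulenone A3. In its favour, ring A, the quaternary C3a and the isopropyl carbon arrive in one convergent step. On the isopropyl group it is better than the chosen plan, which needs an organometallic addition to a hindered ketone; on early placement of the C5 oxygen it is at least equal. Against it here: A3 is cis-fused, so C8a must be epimerised next to the C8 ketone with uncertain thermodynamics. Its C5 silyloxy group is drawn on the β face, opposite to the target, and would need inversion. The carbonyl sits at C8, not C7, so ring B needs a 1,2-transposition. The C1=C2 vinylsilane still has to become the tertiary alcohol on the correct face. A1 offers two β,β-disubstituted enone termini (C3a and C6) to the allene and carries a stereocentre of its own. Mechanistically it is a stepwise cationic process, against a metallacycle process in the chosen plan; both form two C–C bonds. The chosen plan fixes C3a before ring B, whereas this one creates it in the annulation with the wrong fusion. In step count the key steps are equal, but the corrections make the whole route longer.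

Alternative 2: The cut is the C3a–C8a bond of ring A, with C1 taken from the chiral pool. Ozonolysis of terpinen-4-ol A4 gives keto-aldehyde A5, and amine-catalysed aldol condensation contracts it to enal A6. In its favour, the C1 carbinol with its isopropyl group and correct configuration comes from a cheap terpene in one sequence. That is better than the chosen plan, which spends an oxidation and an organocerium addition on C1 and relies on diastereocontrol. Against it here: A6 holds only C8 of ring B. C3a must still be made quaternary by conjugate addition to a β,β-disubstituted enal beside a free tertiary alcohol, C8a must be set, and C4–C7 must be attached and closed to a seven-membered ring. Natural A4 is also not enantiopure. The mechanism is robust polar carbonyl chemistry. For ring A the step count is equal or better; for the whole molecule it is longer, because the chosen plan makes ring B with both alkenes in one step.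

Alternative 3: The cut is the C8–C8a bond. Anodic oxidation of bis(silyl enol ether) A7 turns one enol ether into a radical cation that is trapped by the other, closing ring B as 1,4-dione A8. In its favour, C5, C6 (as acetonide) and C7 are already at their final oxidation level and configuration at ring closure. That is better than the chosen plan, which needs an allylic oxidation and a late dihydroxylation. C8 then needs only hydroxylation on the sole enolisable side of C7, and the trans fusion can be adjusted by equilibration. Against it here: oxidative enol-ether coupling to a seven-membered ring is entropically less favourable than to five- or six-membered rings. A7 must already carry three stereocentres, including the quaternary C3a set without a ring to help. The two ketones of A8 (C1 and C7) must be told apart for the isopropyl addition. The mechanism is single-electron, against two-electron organometallic steps in the chosen plan. After ring closure it is shorter (better); before ring closure it is longer; overall it is not shorter.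

Key step: step 6

Assumptions: (a) ring atoms keep the numbering C1–C8a of the target in all names, also where strict nomenclature would choose other locants; (b) the γ-hydroxy ketones 17–23 are treated as open hydroxy ketones, as the target is drawn; a reversible C1–O–C7 hemiketal would be in equilibrium with them.

Step 1
Reactants: 1 3-methylcyclopent-2-en-1-one
Product: 3 2-bromo-3-methylcyclopent-2-en-1-one, via trans-2,3-dibromo-3-methylcyclopentan-1-one 2 (not isolated)
Conditions: Br2, CH2Cl2, 0 °C; then Et3N, 0 °C to rt
Reagents that add atoms: bromine, BrBr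
Why: Anti addition of bromine to the enone alkene, then base removes the acidic C2–H and the C3 bromide leaves (E1cB), restoring conjugation; this is the classical α-bromination of a cyclic enone.

Step 2
Reactants: 3 2-bromo-3-methylcyclopent-2-en-1-one
Product: 4 (1R)-2-bromo-3-methylcyclopent-2-en-1-ol
Conditions: (S)-2-methyl-CBS-oxazaborolidine (10 mol %), BH3·SMe2, THF, −20 °C
Reagents that add atoms: none
Why: Corey–Bakshi–Shibata reduction, well precedented for 2-halo-cycloalkenones. The brominated alkene arm acts as the large group, so the (S)-catalyst should deliver hydride to the face that gives the (R)-carbinol; this is the only stereocentre made by reagent control.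

Step 3
Reactants: 4 (1R)-2-bromo-3-methylcyclopent-2-en-1-ol; 5 potassium vinyltrifluoroborate
Product: 6 (1R)-2-ethenyl-3-methylcyclopent-2-en-1-ol
Conditions: PdCl2(dppf)·CH2Cl2 (5 mol %), Cs2CO3, THF/H2O 9:1, 70 °C
Reagents that add atoms: none
Why: Suzuki–Miyaura coupling of an alkenyl bromide with a vinyltrifluoroborate; zerovalent palladium inserts into the C(sp2)–Br bond and the free allylic alcohol is a spectator under the carbonate base.

Step 4
Reactants: 6 (1R)-2-ethenyl-3-methylcyclopent-2-en-1-ol
Product: 7 (1R,2R,5R)-1-ethenyl-5-methylbicyclo[3.1.0]hexan-2-ol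
Conditions: Et2Zn, CH2I2, CH2Cl2, −20 to 0 °C
Reagents that add atoms: diiodomethane, ICI
Why: Hydroxyl-directed Simmons–Smith cyclopropanation (Furukawa variant). The zinc alkoxide delivers the carbenoid to the allylic, more electron-rich ring alkene on the face of the oxygen, which sets C8a and the quaternary C3a cis to the hydroxyl; the homoallylic, monosubstituted vinyl group is less nucleophilic and should survive with limited reagent.

Step 5
Reactants: 8 propyne
Product: 10 benzyldimethyl(prop-1-yn-1-yl)silane, via prop-1-yn-1-yllithium 9 (not isolated)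
Conditions: n-BuLi, THF, −78 °C; then BnMe2SiCl, −78 °C to rt
Reagents that add atoms: benzylchlorodimethylsilane, C[Si](C)(Cl)Cc1ccccc1
Why: Deprotonation of the terminal alkyne and silylation of the acetylide. The benzyl group on silicon allows the later removal with fluoride under non-acidic conditions.

Step 6
Reactants: 7 (1R,2R,5R)-1-ethenyl-5-methylbicyclo[3.1.0]hexan-2-ol; 10 benzyldimethyl(prop-1-yn-1-yl)silane
Product: 11 (1R,3aR)-5-[benzyl(dimethyl)silyl]-3a,6-dimethyl-1,2,3,3a,4,7-hexahydroazulen-1-ol
Conditions: [Rh(CO)2Cl]2 (5 mol %), 10 (3 equiv), ClCH2CH2Cl, 80 °C, sealed tube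
Reagents that add atoms: none
Why: Intermolecular rhodium-catalysed (5+2) cycloaddition of a vinylcyclopropane with an alkyne; the closest precedent is the [Rh(CO)2Cl]2-catalysed reaction of 1-substituted, non-activated vinylcyclopropanes with alkynes. Monovalent rhodium binds the vinyl group in its s-cis rotamer (favoured because C8a is fully substituted) and cleaves the C8a–C4 bond to a trivalent rhoda-allyl metallacycle (σ-bond to C4, allyl over C8a–C8–C7). The alkyne inserts at the C7 terminus (C6–C7 bond), and reductive elimination from the eight-membered rhodacycle joins C4 to C5 and returns monovalent rhodium. Ring B is thus closed in one metallacycle-mediated cycloaddition, by migratory insertion followed by C(sp3)–C(sp2) reductive elimination; no stereocentre is created, and C1 and C3a are carried through because none of their bonds is touched. Bond selectivity: rhodium enters the bond from C8a to the CH2 carbon because the other bond ends at the quaternary C3a and would lead to a bridged ring with a bridgehead alkene. Regioselectivity: in the insertion the bulkier alkyne substituent stays away from the forming C–C bond and sits on the rhodium-bound carbon, so silicon should end on C5 and methyl on C6; with propyne itself the same preference would put methyl mainly on C5. The σ-alkyl at C4 has no β-hydrogen because C3a is quaternary, so β-hydride loss cannot divert the intermediate. The free C1 hydroxyl is compatible with this catalyst and is needed in step 7.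

Step 7
Reactants: 11 (1R,3aR)-5-[benzyl(dimethyl)silyl]-3a,6-dimethyl-1,2,3,3a,4,7-hexahydroazulen-1-ol
Product: 12 (1R,3aR,8aR)-5-[benzyl(dimethyl)silyl]-3a,6-dimethyl-1,2,3,3a,4,7,8,8a-octahydroazulen-1-ol
Conditions: [Ir(cod)(PCy3)(py)]PF6 (5 mol %), H2 (1 atm), CH2Cl2, 0 °C to rt
Reagents that add atoms: none
Why: Hydroxyl-directed homogeneous hydrogenation. Iridium binds the allylic C1 α-hydroxyl and adds hydrogen to the α face of the C8=C8a alkene, so H-8a ends α, trans to the C3a methyl. The fully substituted, silyl-bearing C5=C6 alkene is remote from the hydroxyl and hindered and should not react.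

Step 8
Reactants: 12 (1R,3aR,8aR)-5-[benzyl(dimethyl)silyl]-3a,6-dimethyl-1,2,3,3a,4,7,8,8a-octahydroazulen-1-ol
Product: 13 (1R,3aR,8aR)-3a,6-dimethyl-1,2,3,3a,4,7,8,8a-octahydroazulen-1-ol
Conditions: Bu4NF (3 equiv), THF, rt to 50 °C
Reagents that add atoms: none
Why: Fluoride-promoted protodesilylation of a benzyldimethylsilyl alkene. Fluoride cleaves the benzyl group from silicon and the activated silane is then replaced by hydrogen at the same carbon; no acid is present, so the C5=C6 alkene should not migrate.

Step 9
Reactants: 13 (1R,3aR,8aR)-3a,6-dimethyl-1,2,3,3a,4,7,8,8a-octahydroazulen-1-ol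
Product: 14 (3aR,8aR)-3a,6-dimethyl-3,3a,4,7,8,8a-hexahydroazulen-1(2H)-one
Conditions: Dess–Martin periodinane, NaHCO3, CH2Cl2, 0 °C to rt
Reagents that add atoms: none
Why: Dess–Martin oxidation of a secondary alcohol under buffered, non-basic conditions, so the C8a centre next to the new ketone is not epimerised. The C1 carbinol has done its work as relay and directing group and is removed here.

Step 10
Reactants: 14 (3aR,8aR)-3a,6-dimethyl-3,3a,4,7,8,8a-hexahydroazulen-1(2H)-one
Product: 15 (1R,3aR,8aR)-3a,6-dimethyl-1-(propan-2-yl)-1,2,3,3a,4,7,8,8a-octahydroazulen-1-ol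
Conditions: i-PrMgCl, CeCl3 (anhydrous), THF, −78 to 0 °C
Reagents that add atoms: isopropylmagnesium chloride, CC(C)[Mg]Cl
Why: Organocerium 1,2-addition (Imamoto conditions), which suppresses enolisation and β-hydride reduction of the hindered α-branched cyclopentanone. The nucleophile attacks C1 anti to the adjacent C8a–C8 bond and to the axial C3a methyl, both on the β face, so isopropyl enters α and the hydroxyl ends β.

Step 11
Reactants: 15 (1R,3aR,8aR)-3a,6-dimethyl-1-(propan-2-yl)-1,2,3,3a,4,7,8,8a-octahydroazulen-1-ol
Product: 16 (1R,3aR,8aR)-3a,6-dimethyl-1-(propan-2-yl)-1,2,3,3a,4,7,8,8a-octahydroazulene-1,7-diol (both C7 epimers)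
Conditions: SeO2 (0.5 equiv), t-BuOOH, CH2Cl2, rt
Reagents that add atoms: selenium dioxide, O=[Se]=O (oxygen donor, re-oxidised by tert-butyl hydroperoxide, CC(C)(C)OO)
Why: Selenium dioxide allylic oxidation (ene reaction, then [2,3]-sigmatropic shift). Selenium adds to the less substituted C5, and hydrogen is taken from the ring CH2 on the more substituted alkene carbon (ring CH2 before CH3), which places oxygen on C7 and returns the alkene to C5=C6. The C7 configuration is irrelevant because step 12 oxidises it.

Step 12
Reactants: 16 (1R,3aR,8aR)-3a,6-dimethyl-1-(propan-2-yl)-1,2,3,3a,4,7,8,8a-octahydroazulene-1,7-diol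
Product: 17 (1R,3aR,8aR)-1-hydroxy-3a,6-dimethyl-1-(propan-2-yl)-2,3,3a,4,8,8a-hexahydroazulen-7(1H)-one
Conditions: Dess–Martin periodinane, NaHCO3, CH2Cl2, rt
Reagents that add atoms: none
Why: Dess–Martin oxidation of the secondary allylic alcohol to the enone; the tertiary C1 alcohol cannot be oxidised.

Step 13
Reactants: 17 (1R,3aR,8aR)-1-hydroxy-3a,6-dimethyl-1-(propan-2-yl)-2,3,3a,4,8,8a-hexahydroazulen-7(1H)-one
Product: 19 (1R,3aR,8R,8aS)-1,8-dihydroxy-3a,6-dimethyl-1-(propan-2-yl)-2,3,3a,4,8,8a-hexahydroazulen-7(1H)-one, via disodium alkoxide enolate 18 (not isolated)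
Conditions: NaN(SiMe3)2 (2.2 equiv), THF, −78 °C; then 2-(phenylsulfonyl)-3-phenyloxaziridine, −78 °C; NH4Cl (aq)
Reagents that add atoms: 2-(phenylsulfonyl)-3-phenyloxaziridine, O=S(=O)(c1ccccc1)N1OC1c1ccccc1
Why: Davis hydroxylation of the kinetic, cross-conjugated α'-enolate; C8 is the only α-CH2 of the enone. The oxaziridine should approach C8 from the α face, anti to the axial C3a methyl and to the C1 branch on C8a, giving the α-hydroxyl cis to H-8a.

Step 14
Reactants: 19 (1R,3aR,8R,8aS)-1,8-dihydroxy-3a,6-dimethyl-1-(propan-2-yl)-2,3,3a,4,8,8a-hexahydroazulen-7(1H)-one; 20 4-(benzyloxy)benzoyl chloride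
Product: 21 (1R,3aR,8R,8aS)-1-hydroxy-3a,6-dimethyl-7-oxo-1-(propan-2-yl)-1,2,3,3a,4,7,8,8a-octahydroazulen-8-yl 4-(benzyloxy)benzoate
Conditions: Et3N, DMAP (cat.), CH2Cl2, 0 °C to rt
Reagents that add atoms: none
Why: DMAP-catalysed acylation of the only secondary hydroxyl; the hindered tertiary C1 alcohol does not compete at this temperature, and no bond to C8 is broken, so its configuration is kept.

Step 15
Reactants: 21 (1R,3aR,8R,8aS)-1-hydroxy-3a,6-dimethyl-7-oxo-1-(propan-2-yl)-1,2,3,3a,4,7,8,8a-octahydroazulen-8-yl 4-(benzyloxy)benzoate
Product: 22 (1R,3aR,5S,6S,8R,8aS)-1,5,6-trihydroxy-3a,6-dimethyl-7-oxo-1-(propan-2-yl)decahydroazulen-8-yl 4-(benzyloxy)benzoate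
Conditions: OsO4 (5 mol %), N-methylmorpholine N-oxide, citric acid, t-BuOH/H2O, rt
Reagents that add atoms: osmium tetroxide, O=[Os](=O)(=O)=O; N-methylmorpholine N-oxide, C[N+]1([O-])CCOCC1; water, O
Why: Catalytic syn-dihydroxylation (Upjohn conditions; citric acid keeps the medium slightly acidic and helps turnover with electron-poor alkenes). Both oxygens are delivered to the α face because the axial C3a methyl shields the β face of C5 and the C8 ester is equatorial, which sets C5 and C6 in one step.

Step 16
Reactants: 22 (1R,3aR,5S,6S,8R,8aS)-1,5,6-trihydroxy-3a,6-dimethyl-7-oxo-1-(propan-2-yl)decahydroazulen-8-yl 4-(benzyloxy)benzoate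
Product: 23 (1R,3aR,5S,6S,8R,8aS)-1,5,6-trihydroxy-3a,6-dimethyl-7-oxo-1-(propan-2-yl)decahydroazulen-8-yl 4-hydroxybenzoate
Conditions: H2 (1 atm), Pd/C (10 %), EtOAc, rt
Reagents that add atoms: none
Why: Hydrogenolysis of the benzyl aryl ether under neutral conditions; no alkene remains, and the ester, ketone and alcohols are inert to these conditions.

## Compound list

1 | 3-methylcyclopent-2-en-1-one | CC1=CC(=O)CC1 | starting material
2 | trans-2,3-dibromo-3-methylcyclopentan-1-one (racemic) | C[C@]1(Br)CCC(=O)[C@@H]1Br | intermediate (not isolated)
3 | 2-bromo-3-methylcyclopent-2-en-1-one | CC1=C(Br)C(=O)CC1 | intermediate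
4 | (1R)-2-bromo-3-methylcyclopent-2-en-1-ol | O[C@@H]1CCC(C)=C1Br | intermediate
5 | potassium vinyltrifluoroborate | C=C[B-](F)(F)F.[K+] | starting material
6 | (1R)-2-ethenyl-3-methylcyclopent-2-en-1-ol | O[C@@H]1CCC(C)=C1C=C | intermediate
7 | (1R,2R,5R)-1-ethenyl-5-methylbicyclo[3.1.0]hexan-2-ol (hydroxyl cis to the cyclopropane) | O[C@@H]1CC[C@]2(C)C[C@]12C=C | intermediate
8 | propyne | CC#C | starting material
9 | prop-1-yn-1-yllithium | CC#C[Li] | intermediate (not isolated)
10 | benzyldimethyl(prop-1-yn-1-yl)silane | CC#C[Si](C)(C)Cc1ccccc1 | intermediate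
11 | (1R,3aR)-5-[benzyl(dimethyl)silyl]-3a,6-dimethyl-1,2,3,3a,4,7-hexahydroazulen-1-ol | O[C@@H]1CC[C@]2(C)CC([Si](C)(C)Cc3ccccc3)=C(C)CC=C12 | intermediate
12 | (1R,3aR,8aR)-5-[benzyl(dimethyl)silyl]-3a,6-dimethyl-1,2,3,3a,4,7,8,8a-octahydroazulen-1-ol (trans-fused) | O[C@@H]1CC[C@]2(C)CC([Si](C)(C)Cc3ccccc3)=C(C)CC[C@@H]12 | intermediate
13 | (1R,3aR,8aR)-3a,6-dimethyl-1,2,3,3a,4,7,8,8a-octahydroazulen-1-ol | O[C@@H]1CC[C@]2(C)CC=C(C)CC[C@@H]12 | intermediate
14 | (3aR,8aR)-3a,6-dimethyl-3,3a,4,7,8,8a-hexahydroazulen-1(2H)-one | O=C1CC[C@]2(C)CC=C(C)CC[C@@H]12 | intermediate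
15 | (1R,3aR,8aR)-3a,6-dimethyl-1-(propan-2-yl)-1,2,3,3a,4,7,8,8a-octahydroazulen-1-ol | CC(C)[C@]1(O)CC[C@]2(C)CC=C(C)CC[C@H]21 | intermediate
16 | (1R,3aR,8aR)-3a,6-dimethyl-1-(propan-2-yl)-1,2,3,3a,4,7,8,8a-octahydroazulene-1,7-diol (both C7 epimers) | CC(C)[C@]1(O)CC[C@]2(C)CC=C(C)C(O)C[C@H]21 | intermediate
17 | (1R,3aR,8aR)-1-hydroxy-3a,6-dimethyl-1-(propan-2-yl)-2,3,3a,4,8,8a-hexahydroazulen-7(1H)-one | CC(C)[C@]1(O)CC[C@]2(C)CC=C(C)C(=O)C[C@H]21 | intermediate
18 | disodium salt of 17 (C1 alkoxide, C7–C8 enolate) | CC(C)[C@]1([O-])CC[C@]2(C)CC=C(C)C([O-])=C[C@H]21.[Na+].[Na+] | intermediate (not isolated)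
19 | (1R,3aR,8R,8aS)-1,8-dihydroxy-3a,6-dimethyl-1-(propan-2-yl)-2,3,3a,4,8,8a-hexahydroazulen-7(1H)-one | CC(C)[C@]1(O)CC[C@]2(C)CC=C(C)C(=O)[C@H](O)[C@H]21 | intermediate
20 | 4-(benzyloxy)benzoyl chloride | O=C(Cl)c1ccc(OCc2ccccc2)cc1 | starting material
21 | (1R,3aR,8R,8aS)-1-hydroxy-3a,6-dimethyl-7-oxo-1-(propan-2-yl)-1,2,3,3a,4,7,8,8a-octahydroazulen-8-yl 4-(benzyloxy)benzoate | CC(C)[C@]1(O)CC[C@]2(C)CC=C(C)C(=O)[C@H](OC(=O)c3ccc(OCc4ccccc4)cc3)[C@H]21 | intermediate
22 | (1R,3aR,5S,6S,8R,8aS)-1,5,6-trihydroxy-3a,6-dimethyl-7-oxo-1-(propan-2-yl)decahydroazulen-8-yl 4-(benzyloxy)benzoate | CC(C)[C@]1(O)CC[C@]2(C)C[C@H](O)[C@](C)(O)C(=O)[C@H](OC(=O)c3ccc(OCc4ccccc4)cc3)[C@H]21 | intermediate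
23 | (1R,3aR,5S,6S,8R,8aS)-1,5,6-trihydroxy-3a,6-dimethyl-7-oxo-1-(propan-2-yl)decahydroazulen-8-yl 4-hydroxybenzoate | CC(C)[C@]1(O)CC[C@]2(C)C[C@H](O)[C@](C)(O)C(=O)[C@H](OC(=O)c3ccc(O)cc3)[C@H]21 | target

## Step count and least certain steps

Total step count: 16. Longest linear sequence: 15 steps (steps 1–4 and 6–16); step 5 is a one-step branch.

Step 6 (key step). The most likely problem is slow insertion of the hindered internal silylalkyne into the rhoda-allyl intermediate, so that isomerisation of the vinylcyclopropane or catalyst decay competes and regiocontrol erodes; internal alkynes are the less reactive partners in this cycloaddition. The fallback replaces the metallacycle route by carbenoid cyclopropanation and divinylcyclopropane rearrangement. It sets out from 6, which is silylated (t-BuMe2SiCl, imidazole) to the tert-butyldimethylsilyl ether F1. Decomposition of methyl 2-diazobut-3-enoate by Rh2(S-DOSP)4, or its enantiomer if that is the matched catalyst, cyclopropanates the terminal vinyl group of F1. The resulting cis-divinylcyclopropane undergoes Cope rearrangement on heating to the cycloheptadiene ester F2, whose C3a–C4 bond and quaternary centre are set through the boat transition state under catalyst control. i-Bu2AlH reduces the ester to the allylic alcohol F3, MsCl and Et3N give the mesylate F4, and LiEt3BH displaces it to the C6-methyl silyl ether F5. Bu4NF then frees the dienol F6, and hydroxyl-directed hydrogenation under the conditions of step 7 returns to the route at 13.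

Step 11. The most likely problem is poor site selectivity of the ene reaction (attack on the C6 methyl group or on C4) together with partial over-oxidation, because the preference for the ring CH2 is a rule of thumb that ring conformation can override. The fallback replaces C–H oxidation by a 1,3-carbonyl transposition and sets out from 15. Hydroboration–oxidation (BH3·SMe2; NaOH, H2O2) puts oxygen on the less substituted C5 to give the diol F7. Dess–Martin oxidation gives the C5 ketone F8. Dehydrogenation with IBX can go only towards C6–C7, because C3a has no hydrogen, and gives the enone F9. Alkaline H2O2 gives the epoxy ketone F10, and Wharton rearrangement (N2H4·H2O, AcOH, MeOH) moves the alkene to C5=C6 and the oxygen to C7, returning at 16.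

Step 15. The most likely problems are slow osmylation of the hindered, electron-poor enone, with the aryl ester exposed for a long time to the aqueous medium (hydrolysis or acyl shift), and incomplete α-face selectivity. The fallback dihydroxylates before the ester is attached and under hydroxyl direction; it sets out from 19. Stoichiometric OsO4·TMEDA in CH2Cl2 at −78 °C is guided to the α face by hydrogen bonding to the free C8 α-hydroxyl and gives the tetraol F11. 2,2-Dimethoxypropane with pyridinium p-toluenesulfonate protects the cis-5,6-diol as the acetonide F12. Acylation with 20 as in step 14 gives the ester acetonide F13, and aqueous acetic acid removes the acetonide to return at 22.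

Step 13. The most likely problem is imperfect facial control at C8, or competing γ-deprotonation at C4, since the kinetic enolate is formed next to a sodium alkoxide at C1. The fallback changes from enolate hydroxylation plus acylation to a direct α'-acyloxylation with trivalent manganese and sets out from 17. Mn(OAc)3·2H2O with an excess of 4-(benzyloxy)benzoic acid in benzene at reflux should give 21 in one step, and the α-acyloxy ketone can be equilibrated at C8 to the equatorial α-ester with a mild amine base. This fallback makes no compound outside the list (F0) and returns at 21.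

Step 10. The most likely problem is enolisation of 14 towards C8a (loss of the trans fusion) or hydride transfer from the branched nucleophile in place of addition. The fallback uses an sp2 nucleophile followed by hydrogenation and sets out from 14. Isopropenylmagnesium bromide with CeCl3 adds from the α face to give the isopropenyl carbinol F14. Hydrogen with RhCl(PPh3)3 then reduces only the 1,1-disubstituted alkene and returns at 15.

## Further compounds

F1 | step 6 | tert-butyl{[(1R)-2-ethenyl-3-methylcyclopent-2-en-1-yl]oxy}dimethylsilane | CC(C)(C)[Si](C)(C)O[C@@H]1CCC(C)=C1C=C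
F2 | step 6 | methyl (1R,3aR)-1-[(tert-butyldimethylsilyl)oxy]-3a-methyl-1,2,3,3a,4,7-hexahydroazulene-6-carboxylate | CC(C)(C)[Si](C)(C)O[C@@H]1CC[C@]2(C)CC=C(C(=O)OC)CC=C12
F3 | step 6 | {(1R,3aR)-1-[(tert-butyldimethylsilyl)oxy]-3a-methyl-1,2,3,3a,4,7-hexahydroazulen-6-yl}methanol | CC(C)(C)[Si](C)(C)O[C@@H]1CC[C@]2(C)CC=C(CO)CC=C12
F4 | step 6 | {(1R,3aR)-1-[(tert-butyldimethylsilyl)oxy]-3a-methyl-1,2,3,3a,4,7-hexahydroazulen-6-yl}methyl methanesulfonate | CC(C)(C)[Si](C)(C)O[C@@H]1CC[C@]2(C)CC=C(COS(C)(=O)=O)CC=C12
F5 | step 6 | tert-butyl{[(1R,3aR)-3a,6-dimethyl-1,2,3,3a,4,7-hexahydroazulen-1-yl]oxy}dimethylsilane | CC(C)(C)[Si](C)(C)O[C@@H]1CC[C@]2(C)CC=C(C)CC=C12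
F6 | step 6 | (1R,3aR)-3a,6-dimethyl-1,2,3,3a,4,7-hexahydroazulen-1-ol | O[C@@H]1CC[C@]2(C)CC=C(C)CC=C12
F7 | step 11 | (1R,3aR,8aR)-3a,6-dimethyl-1-(propan-2-yl)decahydroazulene-1,5-diol (C5 and C6 not defined) | CC(C)[C@]1(O)CC[C@]2(C)CC(O)C(C)CC[C@H]21
F8 | step 11 | (1R,3aR,8aR)-1-hydroxy-3a,6-dimethyl-1-(propan-2-yl)octahydroazulen-5(1H)-one (C6 not defined) | CC(C)[C@]1(O)CC[C@]2(C)CC(=O)C(C)CC[C@H]21
F9 | step 11 | (1R,3aR,8aR)-1-hydroxy-3a,6-dimethyl-1-(propan-2-yl)-2,3,3a,4,8,8a-hexahydroazulen-5(1H)-one | CC(C)[C@]1(O)CC[C@]2(C)CC(=O)C(C)=CC[C@H]21
F10 | step 11 | 6,7-epoxide of F9 (epoxide face not defined) | CC(C)[C@]1(O)CC[C@]2(C)CC(=O)C3(C)OC3C[C@H]21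
F11 | step 15 | (1R,3aR,5S,6S,8R,8aS)-1,5,6,8-tetrahydroxy-3a,6-dimethyl-1-(propan-2-yl)octahydroazulen-7(1H)-one | CC(C)[C@]1(O)CC[C@]2(C)C[C@H](O)[C@](C)(O)C(=O)[C@H](O)[C@H]21
F12 | step 15 | 5,6-O-isopropylidene acetal of F11 | CC(C)[C@]1(O)CC[C@]2(C)C[C@@H]3OC(C)(C)O[C@]3(C)C(=O)[C@H](O)[C@H]21
F13 | step 15 | 5,6-O-isopropylidene acetal of 22 | CC(C)[C@]1(O)CC[C@]2(C)C[C@@H]3OC(C)(C)O[C@]3(C)C(=O)[C@H](OC(=O)c4ccc(OCc5ccccc5)cc4)[C@H]21
F14 | step 10 | (1S,3aR,8aR)-3a,6-dimethyl-1-(prop-1-en-2-yl)-1,2,3,3a,4,7,8,8a-octahydroazulen-1-ol (same spatial arrangement as 15) | CC(=C)[C@]1(O)CC[C@]2(C)CC=C(C)CC[C@H]21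
F0 | step 13 | none | none
A1 | alternative 1 | (5R)-5-[(tert-butyldimethylsilyl)oxy]-3,6-dimethylcyclohepta-2,6-dien-1-one | CC1=CC(=O)C=C(C)[C@H](O[Si](C)(C)C(C)(C)C)C1
A2 | alternative 1 | trimethyl(4-methylpenta-1,2-dien-3-yl)silane | CC(C)C(=C=C)[Si](C)(C)C
A3 | alternative 1 | cis-fused 5-[(tert-butyldimethylsilyl)oxy]-3a,6-dimethyl-1-(propan-2-yl)-2-(trimethylsilyl)-3,3a,4,5-tetrahydroazulen-8(8aH)-one | CC(C)C1=C([Si](C)(C)C)C[C@]2(C)C[C@@H](O[Si](C)(C)C(C)(C)C)C(C)=CC(=O)[C@H]12
A4 | alternative 2 | (S)-terpinen-4-ol | CC(C)[C@@]1(O)CC=C(C)CC1
A5 | alternative 2 | (3S)-3-hydroxy-6-oxo-3-(propan-2-yl)heptanal | CC(C)[C@@](O)(CC=O)CCC(C)=O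
A6 | alternative 2 | (5R)-5-hydroxy-2-methyl-5-(propan-2-yl)cyclopent-1-ene-1-carbaldehyde | CC(C)[C@]1(O)CCC(C)=C1C=O
A7 | alternative 3 | bis(trimethylsilyl enol ether) of the ring-A ketone carrying the acetonide-protected C4–C8 methyl ketone chain | C=C(O[Si](C)(C)C)[C@@]1(C)OC(C)(C)O[C@H]1C[C@@]2(C)CCC(O[Si](C)(C)C)=C2
A8 | alternative 3 | trans-fused 5,6-(isopropylidenedioxy)-3a,6-dimethyloctahydroazulene-1,7-dione | O=C1CC[C@]2(C)C[C@@H]3OC(C)(C)O[C@]3(C)C(=O)C[C@H]21
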